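The route rests on cutting both O1–C2 bonds of the two chroman units: in each pyran ring C2 is a benzylic methine carrying O1, C3 and phenyl, i.e. a 1-phenylallyl aryl ether once C3 is written as a vinyl carbon. One twofold iridium-catalysed branched allylic etherification of cinnamyl methyl carbonate therefore installs both O1–C2 bonds and both (S) centres at C2 without closing a ring. Its substrate is a methylene-bridged bis-salicylaldehyde (ring A linked through C8, ring B through C6) whose only free hydroxyls are the two chelated 8a-phenols, the 7-oxygens being benzyl ethers; the formyl carbons later become C4 by methylenation, ring-closing metathesis and hydrogenation.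

Key step: step 11

Remark: 3,5-bis(benzyloxy)phenol is taken as a purchased building block, and the (Sa,S,S) ligand is assigned to the (S) ethers from the usual sense of induction of this catalyst family, to be confirmed on a model phenol (the mirror-image ligand is used if the sense is opposite).

Step 1
Reactants: 1 5-methoxyresorcinol
Product: 2 1-methoxy-3,5-bis(methoxymethoxy)benzene
Conditions: NaH, MOMCl, DMF, 0 °C → rt
Reagents that add atoms: chloromethyl methyl ether (MOMCl), COCCl
Why: Williamson O-alkylation of both phenoxides gives the bis-MOM ether, whose two acetal oxygens later direct lithiation to the carbon between them.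

Step 2
Reactants: 3 3,5-bis(benzyloxy)phenol
Product: 4 2,4-bis(benzyloxy)-6-hydroxybenzaldehyde
Conditions: MgCl2, Et3N, (CH2O)n, MeCN, reflux
Reagents that add atoms: paraformaldehyde (as formaldehyde), C=O
Why: Magnesium-mediated ortho-formylation (Casnati–Skattebøl reaction) delivers formaldehyde only to a carbon ortho to the magnesium phenoxide, so the carbon between the two benzyloxy groups is untouched and the two equivalent ortho carbons give one product.

Step 3
Reactants: 4 2,4-bis(benzyloxy)-6-hydroxybenzaldehyde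
Product: 5 3,5-bis(benzyloxy)-2-formylphenyl tert-butyl carbonate
Conditions: Boc2O, i-Pr2NEt, DMAP (cat.), CH2Cl2, rt
Reagents that add atoms: di-tert-butyl dicarbonate, CC(C)(C)OC(=O)OC(=O)OC(C)(C)C
Why: DMAP-catalysed O-acylation of the phenol gives the aryl carbonate, which frees the aldehyde from chelation and later acts as the leaving group for quinone methide formation.

Step 4
Reactants: 2 1-methoxy-3,5-bis(methoxymethoxy)benzene; 5 3,5-bis(benzyloxy)-2-formylphenyl tert-butyl carbonate
Product: 9 3,5-bis(benzyloxy)-2-{[4-methoxy-2,6-bis(methoxymethoxy)phenyl]methyl}phenol, via aryllithium 6 (not isolated), via lithium alkoxide 7 (not isolated), via ortho-quinone methide 8 (not isolated)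
Conditions: n-BuLi, THF, 0 °C (on 2); then 5, −78 → 0 °C; then NaBH4, EtOH, 0 °C → rt
Reagents that add atoms: none
Why: Directed ortho-metalation between the two MOM ethers and 1,2-addition of the aryllithium to the aldehyde are followed by Boc transfer to the alkoxide, loss of tert-butyl carbonate and 1,4-reduction of the quinone methide by borohydride (anionic ortho-quinone methide cascade of O-Boc salicylaldehydes), which gives the diarylmethane without acid so that the MOM ethers survive and the racemic carbinol centre of 7 disappears.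

Step 5
Reactants: 9 3,5-bis(benzyloxy)-2-{[4-methoxy-2,6-bis(methoxymethoxy)phenyl]methyl}phenol
Product: 10 4,6-bis(benzyloxy)-2-hydroxy-3-{[4-methoxy-2,6-bis(methoxymethoxy)phenyl]methyl}benzaldehyde
Conditions: MgCl2, Et3N, (CH2O)n, MeCN, reflux
Reagents that add atoms: paraformaldehyde (as formaldehyde), C=O
Why: The same magnesium-mediated ortho-formylation can reach only the one remaining ortho carbon of the single free phenol on ring B, while ring A, which has no free hydroxyl, is left alone.

Step 6
Reactants: 10 4,6-bis(benzyloxy)-2-hydroxy-3-{[4-methoxy-2,6-bis(methoxymethoxy)phenyl]methyl}benzaldehyde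
Product: 11 4,6-bis(benzyloxy)-2-methoxy-3-{[4-methoxy-2,6-bis(methoxymethoxy)phenyl]methyl}benzaldehyde
Conditions: MeI, K2CO3, DMF, 40 °C
Reagents that add atoms: iodomethane, CI
Why: Williamson O-methylation of the only free phenol fixes the 5-methoxy group of ring B at a stage where every ring A oxygen is still masked.

Step 7
Reactants: 11 4,6-bis(benzyloxy)-2-methoxy-3-{[4-methoxy-2,6-bis(methoxymethoxy)phenyl]methyl}benzaldehyde
Product: 14 4,6-bis(benzyloxy)-3-[(3-formyl-2,6-dihydroxy-4-methoxyphenyl)methyl]-2-methoxybenzaldehyde, via iminium chloride 12 (not isolated), via bis-MOM dialdehyde 13 (not isolated)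
Conditions: POCl3, DMF, 0 °C → rt; then H2O; then HCl, MeOH–THF, 40 °C
Reagents that add atoms: N,N-dimethylformamide, CN(C)C=O; water, O
Why: Vilsmeier–Haack formylation attacks the electron-rich ring A at one of its two equivalent free carbons (ring B is deactivated by its formyl group), and acidic methanolysis then removes both MOM acetals from the now deactivated ring.

Step 8
Reactants: 14 4,6-bis(benzyloxy)-3-[(3-formyl-2,6-dihydroxy-4-methoxyphenyl)methyl]-2-methoxybenzaldehyde
Product: 15 4,6-bis(benzyloxy)-3-{[6-(benzyloxy)-3-formyl-2-hydroxy-4-methoxyphenyl]methyl}-2-methoxybenzaldehyde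
Conditions: BnBr (1.05 equiv), K2CO3 (1.1 equiv), acetone, 50 °C
Reagents that add atoms: benzyl bromide, BrCc1ccccc1
Why: Williamson benzylation is selective for the hydroxyl para to the formyl group, because the ortho hydroxyl is held in a hydrogen bond to the carbonyl and is much less nucleophilic.

Step 9
Reactants: 15 4,6-bis(benzyloxy)-3-{[6-(benzyloxy)-3-formyl-2-hydroxy-4-methoxyphenyl]methyl}-2-methoxybenzaldehyde
Product: 16 4-(benzyloxy)-3-{[6-(benzyloxy)-3-formyl-4-hydroxy-2-methoxyphenyl]methyl}-2-hydroxy-6-methoxybenzaldehyde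
Conditions: MgBr2·OEt2 (3 equiv), toluene–Et2O, 80 °C; dilute HCl work-up
Reagents that add atoms: none
Why: Chelation-controlled Lewis acid ether cleavage lets bromide remove only the benzyl group whose oxygen sits ortho to the ring B formyl group, where magnesium is held between the two oxygens, while the benzyl ethers para to a formyl group and the methyl ethers stay.

Step 10
Reactants: 17 (E)-cinnamyl alcohol
Product: 18 (E)-cinnamyl methyl carbonate
Conditions: ClCO2Me, pyridine, CH2Cl2, 0 °C
Reagents that add atoms: methyl chloroformate, COC(=O)Cl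
Why: O-acylation of the primary allylic alcohol gives the carbonate, whose ionisation by iridium releases methoxide as an internal base.

Step 11
Reactants: 16 4-(benzyloxy)-3-{[6-(benzyloxy)-3-formyl-4-hydroxy-2-methoxyphenyl]methyl}-2-hydroxy-6-methoxybenzaldehyde; 18 (E)-cinnamyl methyl carbonate
Product: 19 4-(benzyloxy)-3-{[6-(benzyloxy)-3-formyl-2-methoxy-4-{[(1S)-1-phenylprop-2-en-1-yl]oxy}phenyl]methyl}-6-methoxy-2-{[(1S)-1-phenylprop-2-en-1-yl]oxy}benzaldehyde
Conditions: [Ir(cod)Cl]2 (4 mol%), (Sa,S,S)-O,O′-(1,1′-binaphthalene-2,2′-diyl) N,N-bis(1-phenylethyl)phosphoramidite (8 mol%), pre-activated with n-PrNH2 and freed of volatiles; 18 (3 equiv), K3PO4, THF, 25–40 °C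
Reagents that add atoms: none
Why: The cyclometalated monovalent iridium phosphoramidite complex ionises carbonate 18 to a phenyl-substituted allyl complex of trivalent iridium, and each phenoxide of 16 attacks the benzylic terminus on the face away from the metal, forming the two O–C bonds of a branched 1-phenylallyl aryl ether (iridium-catalysed enantioselective allylic etherification of phenoxides, a known reaction type). No ring is closed in this step, so no mode of closure applies. Both new stereocentres are set by the catalyst alone: the (Sa,S,S) ligand fixes which face of the allyl unit is exposed and should give the (S) ether at each of the two remote sites independently, so that a wrong-face event ends in a separable diastereomer and the (S,S) product is enriched. The step needs branched over linear attack and O-allylation, which are properties of this catalyst with phenoxides, and reaction at two oxygens only, which the substrate secures because every other oxygen is a benzyl or methyl ether. Because the product is the allyl ether of an acidic, formyl-conjugated phenol the catalyst could re-ionise it, so the reaction is run cool, free of primary amine, and stopped at full conversion.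

Step 12
Reactants: 19 4-(benzyloxy)-3-{[6-(benzyloxy)-3-formyl-2-methoxy-4-{[(1S)-1-phenylprop-2-en-1-yl]oxy}phenyl]methyl}-6-methoxy-2-{[(1S)-1-phenylprop-2-en-1-yl]oxy}benzaldehyde
Product: 20 1-(benzyloxy)-2-{[6-(benzyloxy)-3-ethenyl-2-methoxy-4-{[(1S)-1-phenylprop-2-en-1-yl]oxy}phenyl]methyl}-4-ethenyl-5-methoxy-3-{[(1S)-1-phenylprop-2-en-1-yl]oxy}benzene
Conditions: Ph3PCH3Br (3 equiv), KOt-Bu (2.8 equiv), THF, 0 °C; then 19, −20 → 0 °C
Reagents that add atoms: methyltriphenylphosphonium bromide, C[P+](c1ccccc1)(c1ccccc1)c1ccccc1.[Br-]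
Why: Wittig methylenation with the small unstabilised ylide, preformed with a slight deficit of base so that the base-sensitive ether methines at the (S) centres are not deprotonated, turns both hindered formyl groups into vinyl groups.

Step 13
Reactants: 20 1-(benzyloxy)-2-{[6-(benzyloxy)-3-ethenyl-2-methoxy-4-{[(1S)-1-phenylprop-2-en-1-yl]oxy}phenyl]methyl}-4-ethenyl-5-methoxy-3-{[(1S)-1-phenylprop-2-en-1-yl]oxy}benzene
Product: 21 (2S)-7-(benzyloxy)-8-{[(2S)-7-(benzyloxy)-5-methoxy-2-phenyl-2H-chromen-6-yl]methyl}-5-methoxy-2-phenyl-2H-chromene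
Conditions: second-generation Grubbs catalyst (2 × 5 mol%), CH2Cl2, 40 °C, dark
Reagents that add atoms: none
Why: Twofold ring-closing metathesis joins each aryl vinyl group to the vinyl group of the neighbouring allylic ether with loss of ethylene, closing both six-membered 2H-pyran rings without touching the C2 centres.

Step 14
Reactants: 21 (2S)-7-(benzyloxy)-8-{[(2S)-7-(benzyloxy)-5-methoxy-2-phenyl-2H-chromen-6-yl]methyl}-5-methoxy-2-phenyl-2H-chromene
Product: 22 (2S)-8-{[(2S)-7-hydroxy-5-methoxy-2-phenyl-3,4-dihydro-2H-chromen-6-yl]methyl}-5-methoxy-2-phenyl-3,4-dihydro-2H-chromen-7-ol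
Conditions: H2 (1 atm), 10% Pd/C, EtOAc, rt
Reagents that add atoms: none
Why: Heterogeneous catalytic hydrogenation saturates both C3=C4 bonds and hydrogenolyses the two O-benzyl ethers in one operation, and the neutral solvent and short contact time are chosen to spare the benzylic C2–O1 bonds so that both (S) centres are carried through unchanged.

Compound list
1 | 5-methoxyresorcinol (5-methoxybenzene-1,3-diol) | COc1cc(O)cc(O)c1 | starting material
2 | 1-methoxy-3,5-bis(methoxymethoxy)benzene | COCOc1cc(OC)cc(OCOC)c1 | intermediate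
3 | 3,5-bis(benzyloxy)phenol | Oc1cc(OCc2ccccc2)cc(OCc2ccccc2)c1 | starting material
4 | 2,4-bis(benzyloxy)-6-hydroxybenzaldehyde | O=Cc1c(O)cc(OCc2ccccc2)cc1OCc1ccccc1 | intermediate
5 | 3,5-bis(benzyloxy)-2-formylphenyl tert-butyl carbonate | CC(C)(C)OC(=O)Oc1cc(OCc2ccccc2)cc(OCc2ccccc2)c1C=O | intermediate
6 | [4-methoxy-2,6-bis(methoxymethoxy)phenyl]lithium | [Li]c1c(OCOC)cc(OC)cc1OCOC | intermediate
7 | lithium {2,4-bis(benzyloxy)-6-[(tert-butoxycarbonyl)oxy]phenyl}[4-methoxy-2,6-bis(methoxymethoxy)phenyl]methanolate (racemic) | [Li]OC(c1c(OCOC)cc(OC)cc1OCOC)c1c(OC(=O)OC(C)(C)C)cc(OCc2ccccc2)cc1OCc1ccccc1 | intermediate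
8 | 3,5-bis(benzyloxy)-6-{[4-methoxy-2,6-bis(methoxymethoxy)phenyl]methylidene}cyclohexa-2,4-dien-1-one | O=C1C=C(OCc2ccccc2)C=C(OCc2ccccc2)C1=Cc1c(OCOC)cc(OC)cc1OCOC | intermediate
9 | 3,5-bis(benzyloxy)-2-{[4-methoxy-2,6-bis(methoxymethoxy)phenyl]methyl}phenol | COCOc1cc(OC)cc(OCOC)c1Cc1c(O)cc(OCc2ccccc2)cc1OCc1ccccc1 | intermediate
10 | 4,6-bis(benzyloxy)-2-hydroxy-3-{[4-methoxy-2,6-bis(methoxymethoxy)phenyl]methyl}benzaldehyde | COCOc1cc(OC)cc(OCOC)c1Cc1c(O)c(C=O)c(OCc2ccccc2)cc1OCc1ccccc1 | intermediate
11 | 4,6-bis(benzyloxy)-2-methoxy-3-{[4-methoxy-2,6-bis(methoxymethoxy)phenyl]methyl}benzaldehyde | COCOc1cc(OC)cc(OCOC)c1Cc1c(OC)c(C=O)c(OCc2ccccc2)cc1OCc1ccccc1 | intermediate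
12 | N-{[3-{[4,6-bis(benzyloxy)-3-formyl-2-methoxyphenyl]methyl}-6-methoxy-2,4-bis(methoxymethoxy)phenyl]methylidene}-N-methylmethanaminium chloride | C[N+](C)=Cc1c(OC)cc(OCOC)c(Cc2c(OC)c(C=O)c(OCc3ccccc3)cc2OCc2ccccc2)c1OCOC.[Cl-] | intermediate
13 | 4,6-bis(benzyloxy)-3-{[3-formyl-4-methoxy-2,6-bis(methoxymethoxy)phenyl]methyl}-2-methoxybenzaldehyde | COCOc1cc(OC)c(C=O)c(OCOC)c1Cc1c(OC)c(C=O)c(OCc2ccccc2)cc1OCc1ccccc1 | intermediate
14 | 4,6-bis(benzyloxy)-3-[(3-formyl-2,6-dihydroxy-4-methoxyphenyl)methyl]-2-methoxybenzaldehyde | COc1cc(O)c(Cc2c(OC)c(C=O)c(OCc3ccccc3)cc2OCc2ccccc2)c(O)c1C=O | intermediate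
15 | 4,6-bis(benzyloxy)-3-{[6-(benzyloxy)-3-formyl-2-hydroxy-4-methoxyphenyl]methyl}-2-methoxybenzaldehyde | COc1cc(OCc2ccccc2)c(Cc2c(OC)c(C=O)c(OCc3ccccc3)cc2OCc2ccccc2)c(O)c1C=O | intermediate
16 | 4-(benzyloxy)-3-{[6-(benzyloxy)-3-formyl-4-hydroxy-2-methoxyphenyl]methyl}-2-hydroxy-6-methoxybenzaldehyde | COc1cc(OCc2ccccc2)c(Cc2c(OCc3ccccc3)cc(O)c(C=O)c2OC)c(O)c1C=O | intermediate
17 | (E)-cinnamyl alcohol | OC/C=C/c1ccccc1 | starting material
18 | (E)-cinnamyl methyl carbonate | COC(=O)OC/C=C/c1ccccc1 | intermediate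
19 | 4-(benzyloxy)-3-{[6-(benzyloxy)-3-formyl-2-methoxy-4-{[(1S)-1-phenylprop-2-en-1-yl]oxy}phenyl]methyl}-6-methoxy-2-{[(1S)-1-phenylprop-2-en-1-yl]oxy}benzaldehyde | COc1cc(OCc2ccccc2)c(Cc2c(OCc3ccccc3)cc(O[C@@H](C=C)c3ccccc3)c(C=O)c2OC)c(O[C@@H](C=C)c2ccccc2)c1C=O | intermediate
20 | 1-(benzyloxy)-2-{[6-(benzyloxy)-3-ethenyl-2-methoxy-4-{[(1S)-1-phenylprop-2-en-1-yl]oxy}phenyl]methyl}-4-ethenyl-5-methoxy-3-{[(1S)-1-phenylprop-2-en-1-yl]oxy}benzene | COc1cc(OCc2ccccc2)c(Cc2c(OCc3ccccc3)cc(O[C@@H](C=C)c3ccccc3)c(C=C)c2OC)c(O[C@@H](C=C)c2ccccc2)c1C=C | intermediate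
21 | (2S)-7-(benzyloxy)-8-{[(2S)-7-(benzyloxy)-5-methoxy-2-phenyl-2H-chromen-6-yl]methyl}-5-methoxy-2-phenyl-2H-chromene | COc1cc(OCc2ccccc2)c(Cc2c(OCc3ccccc3)cc3c(c2OC)C=C[C@@H](c2ccccc2)O3)c2c1C=C[C@@H](c1ccccc1)O2 | intermediate
22 | (2S)-8-{[(2S)-7-hydroxy-5-methoxy-2-phenyl-3,4-dihydro-2H-chromen-6-yl]methyl}-5-methoxy-2-phenyl-3,4-dihydro-2H-chromen-7-ol | COc1cc(O)c(Cc2c(O)cc3c(c2OC)CC[C@@H](c2ccccc2)O3)c2c1CC[C@@H](c1ccccc1)O2 | target

Total step count: 14 steps.
Longest linear sequence: 12 steps (from 3 through steps 2–9 and 11–14).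

Steps most likely to fail

Step 11. The second etherification may stall on the hindered, chelated phenoxides, and the catalyst may re-ionise the product ethers, which would drain material to the linear cinnamyl ethers and erode the configuration at C2. Fallback: setting out from 16, both formyl groups are methylenated first with an excess of methylidenetriphenylphosphorane (the first two equivalents serve as base for the phenols), giving the bis(2-vinylphenol) 3-(benzyloxy)-2-{[6-(benzyloxy)-3-ethenyl-4-hydroxy-2-methoxyphenyl]methyl}-6-ethenyl-5-methoxyphenol F1. Its phenoxides are unchelated, more nucleophilic and poorer leaving groups; they are etherified with 18 under the same iridium catalyst, which gives 20, where the route is rejoined.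

Step 4. The aryllithium may attack the carbonate carbonyl instead of the aldehyde, or the quinone methide may be captured by a second aryl nucleophile or by phenoxide before hydride arrives. Fallback: setting out from 4, NaBH4 reduces the aldehyde to the salicyl alcohol 3,5-bis(benzyloxy)-2-(hydroxymethyl)phenol F2, whose phenol is selectively acylated with Boc2O to 3,5-bis(benzyloxy)-2-(hydroxymethyl)phenyl tert-butyl carbonate F3. Aryllithium 6 is transmetalated with MgBr2·OEt2 to [4-methoxy-2,6-bis(methoxymethoxy)phenyl]magnesium bromide F4. An excess of F4 deprotonates the alcohol of F3, which triggers Boc transfer and loss of tert-butyl carbonate to give the unsubstituted quinone methide 3,5-bis(benzyloxy)-6-methylidenecyclohexa-2,4-dien-1-one F5; conjugate addition of F4 to F5 gives 9, where the route is rejoined.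

Step 14. Palladium may hydrogenolyse the allylic, benzylic C2–O1 bonds of the chromenes before the C3=C4 bonds are saturated, which would open the pyran rings. Fallback: setting out from 21, the two C3=C4 bonds are first saturated with H2 over the homogeneous catalyst RhCl(PPh3)3, which does not cleave C–O bonds, to give (2S)-7-(benzyloxy)-8-{[(2S)-7-(benzyloxy)-5-methoxy-2-phenyl-3,4-dihydro-2H-chromen-6-yl]methyl}-5-methoxy-2-phenyl-3,4-dihydro-2H-chromene F6. The benzyl ethers of F6, now on plain flavans, are then removed with H2 over Pd(OH)2/C, which gives 22.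

Further compounds
F1 | step 11 | 3-(benzyloxy)-2-{[6-(benzyloxy)-3-ethenyl-4-hydroxy-2-methoxyphenyl]methyl}-6-ethenyl-5-methoxyphenol | COc1cc(OCc2ccccc2)c(Cc2c(OCc3ccccc3)cc(O)c(C=C)c2OC)c(O)c1C=C
F2 | step 4 | 3,5-bis(benzyloxy)-2-(hydroxymethyl)phenol | OCc1c(O)cc(OCc2ccccc2)cc1OCc1ccccc1
F3 | step 4 | 3,5-bis(benzyloxy)-2-(hydroxymethyl)phenyl tert-butyl carbonate | CC(C)(C)OC(=O)Oc1cc(OCc2ccccc2)cc(OCc2ccccc2)c1CO
F4 | step 4 | [4-methoxy-2,6-bis(methoxymethoxy)phenyl]magnesium bromide | Br[Mg]c1c(OCOC)cc(OC)cc1OCOC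
F5 | step 4 | 3,5-bis(benzyloxy)-6-methylidenecyclohexa-2,4-dien-1-one | C=C1C(=O)C=C(OCc2ccccc2)C=C1OCc1ccccc1
F6 | step 14 | (2S)-7-(benzyloxy)-8-{[(2S)-7-(benzyloxy)-5-methoxy-2-phenyl-3,4-dihydro-2H-chromen-6-yl]methyl}-5-methoxy-2-phenyl-3,4-dihydro-2H-chromene | COc1cc(OCc2ccccc2)c(Cc2c(OCc3ccccc3)cc3c(c2OC)CC[C@@H](c2ccccc2)O3)c2c1CC[C@@H](c1ccccc1)O2
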